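**Structural features**

The target 19 is a monocyclic tetrahydrofuran (ring A: O1, C2, C3, C4, C5) in which C5 is an unsubstituted CH2. C2 carries a 3,4-dimethoxyphenyl group, C3 a methyl group, and C4 an exocyclic carbinol carbon C6 that bears the hydroxyl and the second 3,4-dimethoxyphenyl group. Four stereocentres stand in an unbroken chain C2–C3–C4–C6 (2S,3S,4R,6R): aryl and methyl are trans across C2–C3, methyl and the C6 arm are cis across C3–C4, and C6 lies outside the ring next to C4. Both benzylic C–O bonds (C2–O1 and C6–OH) sit on electron-rich rings and ionise easily under acid, so epimerisation at C2, opening of ring A and loss of the C6 hydroxyl are the fragile points; a carbonyl group on C6 or on the C3 arm also makes C4 or C3 epimerisable. The real difficulty is the cis relation of the two one-carbon arms on C3 and C4, which a monocyclic tetrahydrofuran does not favour, together with the exocyclic centre C6 and the absolute configuration. The key step uses the fact that the methyl carbon and C6 can be tied together as the carbonyl and acetal carbons of a butenolide whose ring alkene is C3=C4, while the triad C2–O1–C5 is a carbonyl ylide of 3,4-dimethoxybenzaldehyde. Suprafacial addition to that ring-locked Z-alkene delivers the cis C3/C4 pair, and the acetal stereocentre on the future C6 decides the face.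

**Logic of the disconnections**

19 ⇒ 16 + 18 (18 from 17). The C6–aryl bond is cut. C6 is the only centre outside ring A and an aryl nucleophile is trivially available. The cut removes one ring and one stereocentre and leaves a single ring with three contiguous centres. The forward addition must take the Felkin–Anh face of the C6 carbonyl of 16 (anti to C3, the more substituted α-branch) and must not enolise C4.

16 ⇒ 15. The C6=O bond is exchanged for two C6–OCH3 bonds. The carbonyl would not survive the hydride steps that create the methyl group and would make C4 epimerisable throughout. The gain is a robust, non-epimerisable C6 during three steps. The demand is an unmasking mild enough to spare C4 and the benzylic C2–O1 bond.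

15 ⇒ 14 ⇒ 13 ⇒ 12. The three C–H bonds of the C3 methyl are traced back to a C–O bond (sulfonate, alcohol) and then to an ester carbonyl. This gives the two arms on C3 and C4 different oxidation levels (ester against acetal), so they can never be confused. The forward sequence needs an acetal that is inert to hydride and sulfonylation, and a displacement that is faster than participation by the neighbouring acetal oxygen.

12 ⇒ 11. The ester O–CH3 bond and the two C6–OCH3 bonds are replaced by the lactone C(=O)–O–C6 link and the C6–O bond to the auxiliary. Both arms are thereby tied into one cis-fused γ-lactone acetal, which explains their cis relation and brings in the element of absolute control. The forward step must open this pseudo-ester completely with methanol and acid without cleaving C2–O1; it returns 4 for reuse.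

11 ⇒ 9 + 5 (through 10). The C5–C4 and C2–C3 bonds are cut, the two C–C bonds of ring A that flank the cis pair. Each fragment then derives from one aldehyde, and one step accounts for ring A, two skeletal bonds and three stereocentres. The forward union needs regiocontrol (C5 to the β-carbon, C2 to the α-carbon of 5), attack anti to the alkoxy group of 5, and exo placement of the aryl group.

9 ⇒ 8 ⇒ 6 + 7. The C2–Cl bond is exchanged for a C2–O bond, and the two C2–O bonds of 8 are cut back to the carbonyl of 6. The symmetrical acetal 8 is preferred to a mixed methyl acetal because chloride exchange can then expel only one kind of alkoxy group and give only 9. The demand is that 9, which ionises very easily, is made and consumed without delay.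

5 ⇒ 3 + 4, and 3 ⇒ 1 (through 2). The exocyclic acetal C–O bond of 5 is cut, and the lactone carbonyl and hemiacetal hydroxyl of 3 are traced to an oxidative excision of the formyl carbon of 1. The gain is a chiral-pool auxiliary on a four-carbon unit from a bulk aldehyde. The demand is that the acetal centre equilibrates under acid while the 5S epimer crystallises.

**Other disconnections considered**

Alternative 1: The cut removes C3–C4 and C3–C6, which places C3, C4 and C6 in a cyclopropane fused to a γ-lactone. In this arrangement the lactone carbonyl is the latent C3 methyl, the lactone O–CH2 is C5, and the aroyl carbonyl on C3 is C2. Forward, the metal carbene generated from diazo ketoester A1 with Rh2(OAc)4, or a chiral congener such as Rh2(S-PTTL)4, would add to the tethered E-alkene and give bicycle A2. An oxygen nucleophile would then open the donor–acceptor cyclopropane at C6 with inversion; after that the C2 carbonyl is reduced, the lactone is taken down to the methyl group, and O1 is closed from the C5 oxygen onto benzylic C2.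
- In its favour: C4 and C6 are set together and stereospecifically, from the E geometry of the alkene and one SN2-type inversion. A descriptor check shows that this pairing corresponds to the 4R,6R relation of 19. On this point the alternative is better than the chosen plan, which leaves C6 to a substrate-controlled addition in step 11. The thermodynamically preferred trans lactone also maps onto the cis C3/C4 relation.
- Against it here: absolute configuration would rest on catalyst control over an acceptor/acceptor carbene, a class in which high enantioselectivity is harder to reach than with diazoacetates. The veratryl donor makes a ring-opened benzylic cation accessible, so the inversion at C6 may leak. The endgame must distinguish two benzylic oxygens, turn a lactone carbonyl into a methyl group while freeing the C5 oxygen, and close ring A at C2 without the C6 hydroxyl closing the isomeric 2,5-diaryl ring, which calls for protecting-group steps.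
- Comparison: structurally it builds ring A last, whereas the chosen plan builds it first with three centres at once. Mechanistically it is a stereospecific sequence set against a face-selective cycloaddition followed by a Felkin–Anh addition. In step count it is expected to be equal at best and probably longer.

Alternative 2: The cut removes C4–C3 and the bond between C6 and the carbon that becomes the C3 methyl. Forward, amide A3 would be converted with Tf2O and collidine into a keteniminium ion that adds [2+2] to the tethered vinyl group; hydrolysis would give cyclobutanone A4, in which ring A and a four-membered ring share C3–C4. Aryl addition to the C6 carbonyl, cleavage of the C6–CH2 bond of the four-membered ring, and reduction at C6 would follow.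
- In its favour: ring A and the cis C3/C4 relation arise together from the single C2 stereocentre of A3. The methyl group emerges at the right oxidation level without a deoxygenation sequence, which is a point on which this alternative is better than the chosen plan (three steps are spent there on carbonyl to methyl).
- Against it here: A3 is a doubly activated (benzylic and allylic) ether of an electron-rich arene, and it must survive Tf2O and triflate salts. The arene can attack the keteniminium ion, and a β-alkoxy amide can eliminate. The C2 centre must be bought by a separate asymmetric step. The ring cleavage must break C6–CH2 and not C6–C4, whereas radical scission would be expected to prefer the more substituted C4. Finally, C6 would be set by hydride addition to a ketone, which on the Felkin–Anh model uses the same face as the aryl group in step 11 and therefore points to the C6 epimer A5 of 19, so reagent control would be needed.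
- Comparison: it is equal to the chosen plan in making ring A and three ring centres in one step. It is weaker in the source of absolute configuration and in the fragility of its substrate. The step count is expected to be similar.

Alternative 3: The cut removes C3–C4 only. Forward, a palladium hydride generated from zerovalent palladium (Pd2(dba)3) and acetic acid would add to the aryl alkyne of enyne A6; the vinylpalladium would insert the tethered vinyl group and a silane would reduce the CH2–Pd bond to the methyl group, giving arylidene tetrahydrofuran A7.
- In its favour: it is catalytic and very short, and the methyl group is formed directly. In step economy it is clearly better than the chosen plan, and the 2,3-trans relation should follow from a pseudo-equatorial aryl group in the cyclisation.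
- Against it here: the C2 centre of A6 again needs its own asymmetric step, and the doubly activated ether may ionise to an allylpalladium species under the zerovalent palladium and acid. The decisive point is stereochemical. Hydropalladation is syn, so the aryl group of A7 is cis to C5 (Z). A syn hydrometalation–oxidation that puts hydrogen on C4 anti to the C3 methyl (as the cis C3/C4 relation requires) then places the C6 oxygen in the S sense. The expected product is therefore A5, not 19, and an inversion or an oxidation–reduction at C6 would have to be added.
- Comparison: structurally it is the most direct route to the carbon skeleton. Mechanistically it sets C3 by diastereoselection from C2, which is comparable to the exo-selectivity question of the chosen plan, but it leaves C6 in the wrong sense, whereas the chosen plan predicts the right one. Its step count stays lower even with the correction.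

Key step: step 5

Remark on the chemistry: (+)-menthol is taken as the (1S,2R,5S) enantiomer. Its crystalline acetal 5 then has the 5S configuration, which is the one that leads to the 2S,3S,4R,6R series.

**Route**

Step 1
Reactants: 1 furfural
Product: 3 5-hydroxyfuran-2(5H)-one (racemic), via furfural endoperoxide 2 (not isolated)
Conditions: O2, rose bengal (cat.), MeOH, visible light, 20 °C
Reagents that add atoms: dioxygen, O=O
Why: Dye-sensitised photooxygenation of a furan: singlet oxygen adds [4+2] across the diene, methanol attacks the formyl group of the endoperoxide, and fragmentation expels it as methyl formate to leave the γ-hydroxybutenolide. No stereocentre is controlled here.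

Step 2
Reactants: 3 5-hydroxyfuran-2(5H)-one, 4 (+)-menthol
Product: 5 (5S)-5-{[(1S,2R,5S)-2-isopropyl-5-methylcyclohexyl]oxy}furan-2(5H)-one
Conditions: CSA (cat.), toluene, reflux (Dean–Stark); crystallisation from hexane, −20 °C; mother liquor re-equilibrated with CSA (cat.) and recrystallised
Reagents that add atoms: none
Why: Acid-catalysed acetalisation of the pseudo-acid hydroxyl. The acetal carbon epimerises through its oxocarbenium ion under the same acid and the less soluble 5S epimer is drawn out by crystallisation (crystallisation-induced diastereomer transformation), which sets the only stereocentre of 5.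

Step 3
Reactants: 6 veratraldehyde, 7 (trimethylsilyl)methanol
Product: 8 4-{bis[(trimethylsilyl)methoxy]methyl}-1,2-dimethoxybenzene
Conditions: 7 (2.4 equiv), p-TsOH·H2O (cat.), cyclohexane, reflux (Dean–Stark); Et3N quench
Reagents that add atoms: none
Why: Acid-catalysed acetalisation driven by azeotropic removal of water. The symmetrical acetal is chosen so that the next step can expel only a (trimethylsilyl)methoxy group.

Step 4
Reactants: 8 4-{bis[(trimethylsilyl)methoxy]methyl}-1,2-dimethoxybenzene
Product: 9 4-{chloro[(trimethylsilyl)methoxy]methyl}-1,2-dimethoxybenzene (racemic; chloro(3,4-dimethoxyphenyl)methyl (trimethylsilyl)methyl ether)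
Conditions: AcCl (1.05 equiv), CH2Cl2, 0 °C → rt; volatiles removed in vacuo under argon; crude oil used at once
Reagents that add atoms: acetyl chloride, CC(Cl)=O
Why: Acyl chloride cleavage of an acetal: O-acylation, loss of (trimethylsilyl)methyl acetate and chloride capture of the aryl-stabilised oxocarbenium ion give the α-chloro ether. Its stereocentre is racemic and is erased in the next step.

Step 5
Reactants: 9 4-{chloro[(trimethylsilyl)methoxy]methyl}-1,2-dimethoxybenzene, 5 (5S)-5-{[(1S,2R,5S)-2-isopropyl-5-methylcyclohexyl]oxy}furan-2(5H)-one
Product: 11 (3S,3aR,6S,6aS)-6-(3,4-dimethoxyphenyl)-3-{[(1S,2R,5S)-2-isopropyl-5-methylcyclohexyl]oxy}tetrahydro-1H,3H-furo[3,4-c]furan-1-one (cis-fused; aryl exo, alkoxy exo), via carbonyl ylide 10 (not isolated)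
Conditions: CsF (3 equiv, flame-dried), MeCN, rt; 9 (1.8 equiv) added slowly to 5 and CsF
Reagents that add atoms: none
Why: Fluoride attacks silicon of 9 while chloride leaves (1,3-elimination), unmasking the non-stabilised carbonyl ylide 10, a nucleophilic 4π dipole whose carbanionic CH2 terminus (C5) and veratryl-stabilised oxocarbenium terminus (C2) are clearly differentiated. The closest known reaction type is the fluoride-induced generation of such ylides from α-chloroalkyl silylmethyl ethers and their [3+2] addition to acrylates, maleates and enones, combined with the established anti-selective dipolar additions to 5-alkoxybutenolides. Ring A closes by an intermolecular, concerted but asynchronous suprafacial [3+2] (4π + 2π) cycloaddition, so both ring bonds form on one face of the Z-alkene and no Baldwin-type cyclisation is involved; in the stepwise limit the lactone enolate carbon would collapse onto the oxocarbenium carbon in a 5-(enolexo)-endo mode. Regiochemistry (C5 to the β-carbon, C2 to the α-carbon) follows from matching the CH2 terminus, which carries the larger HOMO coefficient, with the β-carbon of the enoate, which carries the larger LUMO coefficient. C4 and C3 are set by approach of the dipole to the face anti to the menthyloxy group on the adjacent acetal carbon, and their cis relation is guaranteed by suprafacial addition to a ring-locked Z-alkene. C2 is set by exo approach of the anti (E) ylide, which keeps the oxygen bridge away from the lactone and places the aryl group on the convex face, trans to the lactone carbonyl. The step therefore needs regio-, π-facial and exo selectivity; the first is secured by the donor aryl group, the second by the acetal stereocentre, and the third rests on sterics alone and is the least secure. Slow addition of 9 keeps the ylide concentration low and limits self-trapping.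

Step 6
Reactants: 11 (3S,3aR,6S,6aS)-6-(3,4-dimethoxyphenyl)-3-{[(1S,2R,5S)-2-isopropyl-5-methylcyclohexyl]oxy}tetrahydro-1H,3H-furo[3,4-c]furan-1-one
Product: 12 methyl (2S,3S,4R)-2-(3,4-dimethoxyphenyl)-4-(dimethoxymethyl)tetrahydrofuran-3-carboxylate
Conditions: HCl (anhydrous, ca. 0.5 M in MeOH), 0 °C → rt; NaHCO3 quench
Reagents that add atoms: methanol, CO
Why: Acid-catalysed methanolysis of a lactone acetal (pseudo-ester): ionisation at the acetal carbon, capture by methanol and Fischer esterification of the freed acid give the open ester dimethyl acetal and release (+)-menthol. No stereocentre is touched, and the ester on C3 reduces the tendency of the benzylic C2–O1 bond to ionise.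

Step 7
Reactants: 12 methyl (2S,3S,4R)-2-(3,4-dimethoxyphenyl)-4-(dimethoxymethyl)tetrahydrofuran-3-carboxylate
Product: 13 [(2S,3R,4R)-2-(3,4-dimethoxyphenyl)-4-(dimethoxymethyl)tetrahydrofuran-3-yl]methanol
Conditions: LiAlH4 (1.5 equiv), THF, 0 °C; Fieser work-up (H2O, aq. NaOH)
Reagents that add atoms: none
Why: Hydride reduction of the ester to the primary alcohol. The dimethyl acetal is inert to hydride and the basic work-up keeps it intact.

Step 8
Reactants: 13 [(2S,3R,4R)-2-(3,4-dimethoxyphenyl)-4-(dimethoxymethyl)tetrahydrofuran-3-yl]methanol
Product: 14 [(2S,3R,4R)-2-(3,4-dimethoxyphenyl)-4-(dimethoxymethyl)tetrahydrofuran-3-yl]methyl 4-methylbenzenesulfonate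
Conditions: TsCl (1.3 equiv), Et3N, DMAP (cat.), CH2Cl2, 0 °C → rt
Reagents that add atoms: 4-methylbenzenesulfonyl chloride, Cc1ccc(cc1)S(Cl)(=O)=O
Why: Sulfonylation of a primary alcohol under buffered basic conditions, which the acetal tolerates.

Step 9
Reactants: 14 [(2S,3R,4R)-2-(3,4-dimethoxyphenyl)-4-(dimethoxymethyl)tetrahydrofuran-3-yl]methyl 4-methylbenzenesulfonate
Product: 15 (2S,3S,4R)-2-(3,4-dimethoxyphenyl)-4-(dimethoxymethyl)-3-methyltetrahydrofuran
Conditions: LiEt3BH (3 equiv), THF, 0 °C → rt; H2O quench
Reagents that add atoms: none
Why: SN2 displacement of a primary sulfonate by a powerful hydride donor gives the methyl group. The reaction is run cold so that hydride delivery outruns participation by the cis acetal oxygen.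

Step 10
Reactants: 15 (2S,3S,4R)-2-(3,4-dimethoxyphenyl)-4-(dimethoxymethyl)-3-methyltetrahydrofuran
Product: 16 (3R,4S,5S)-5-(3,4-dimethoxyphenyl)-4-methyltetrahydrofuran-3-carbaldehyde
Conditions: 1 M aq. HCl, THF, 0 °C; NaHCO3; crude used at once
Reagents that add atoms: water, O
Why: Acid-catalysed hydrolysis of the dimethyl acetal through its oxocarbenium ion. Low temperature and immediate use are meant to keep C4 (α to the new carbonyl and cis to the methyl group) from equilibrating.

Step 11
Reactants: 16 (3R,4S,5S)-5-(3,4-dimethoxyphenyl)-4-methyltetrahydrofuran-3-carbaldehyde, 17 4-bromo-1,2-dimethoxybenzene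
Product: 19 (R)-(3,4-dimethoxyphenyl)[(3R,4S,5S)-5-(3,4-dimethoxyphenyl)-4-methyltetrahydrofuran-3-yl]methanol, via 3,4-dimethoxyphenylmagnesium bromide 18 (not isolated)
Conditions: 17, Mg, THF, 40 °C; then 16, THF, −78 °C → −40 °C; H2O (pH 7 buffer)
Reagents that add atoms: none
Why: Grignard addition to an α-branched aldehyde under Felkin–Anh control. The aryl group approaches anti to C3 (the more substituted α-substituent) along the Bürgi–Dunitz trajectory past the α-hydrogen, which corresponds to the 6R configuration. The low basicity of the aryl Grignard and the low temperature limit enolisation at C4.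

**Compound list**

1 | furfural (furan-2-carbaldehyde) | O=Cc1ccco1 | starting material
2 | furfural endoperoxide (2,3,7-trioxabicyclo[2.2.1]hept-5-ene-1-carbaldehyde, racemic) | O=CC12OOC(C=C1)O2 | intermediate
3 | 5-hydroxyfuran-2(5H)-one (racemic) | O=C1OC(O)C=C1 | intermediate
4 | (+)-menthol, (1S,2R,5S)-2-isopropyl-5-methylcyclohexan-1-ol | CC(C)[C@H]1CC[C@H](C)C[C@@H]1O | starting material
5 | (5S)-5-{[(1S,2R,5S)-2-isopropyl-5-methylcyclohexyl]oxy}furan-2(5H)-one | O=C1O[C@H](O[C@H]2C[C@@H](C)CC[C@@H]2C(C)C)C=C1 | intermediate
6 | veratraldehyde (3,4-dimethoxybenzaldehyde) | COc1ccc(C=O)cc1OC | starting material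
7 | (trimethylsilyl)methanol | C[Si](C)(C)CO | starting material
8 | 4-{bis[(trimethylsilyl)methoxy]methyl}-1,2-dimethoxybenzene | COc1ccc(C(OC[Si](C)(C)C)OC[Si](C)(C)C)cc1OC | intermediate
9 | 4-{chloro[(trimethylsilyl)methoxy]methyl}-1,2-dimethoxybenzene (racemic) | COc1ccc(C(Cl)OC[Si](C)(C)C)cc1OC | intermediate
10 | carbonyl ylide, (3,4-dimethoxybenzylidene)(methylene)oxonium ylide | COc1ccc(C=[O+][CH2-])cc1OC | intermediate
11 | (3S,3aR,6S,6aS)-6-(3,4-dimethoxyphenyl)-3-{[(1S,2R,5S)-2-isopropyl-5-methylcyclohexyl]oxy}tetrahydro-1H,3H-furo[3,4-c]furan-1-one | COc1ccc([C@H]2OC[C@H]3[C@@H]2C(=O)O[C@@H]3O[C@H]2C[C@@H](C)CC[C@@H]2C(C)C)cc1OC | intermediate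
12 | methyl (2S,3S,4R)-2-(3,4-dimethoxyphenyl)-4-(dimethoxymethyl)tetrahydrofuran-3-carboxylate | COc1ccc([C@H]2OC[C@H](C(OC)OC)[C@@H]2C(=O)OC)cc1OC | intermediate
13 | [(2S,3R,4R)-2-(3,4-dimethoxyphenyl)-4-(dimethoxymethyl)tetrahydrofuran-3-yl]methanol | COc1ccc([C@H]2OC[C@H](C(OC)OC)[C@@H]2CO)cc1OC | intermediate
14 | [(2S,3R,4R)-2-(3,4-dimethoxyphenyl)-4-(dimethoxymethyl)tetrahydrofuran-3-yl]methyl 4-methylbenzenesulfonate | COc1ccc([C@H]2OC[C@H](C(OC)OC)[C@@H]2COS(=O)(=O)c2ccc(C)cc2)cc1OC | intermediate
15 | (2S,3S,4R)-2-(3,4-dimethoxyphenyl)-4-(dimethoxymethyl)-3-methyltetrahydrofuran | COc1ccc([C@H]2OC[C@H](C(OC)OC)[C@@H]2C)cc1OC | intermediate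
16 | (3R,4S,5S)-5-(3,4-dimethoxyphenyl)-4-methyltetrahydrofuran-3-carbaldehyde | COc1ccc([C@H]2OC[C@H](C=O)[C@@H]2C)cc1OC | intermediate
17 | 4-bromo-1,2-dimethoxybenzene (4-bromoveratrole) | COc1ccc(Br)cc1OC | starting material
18 | (3,4-dimethoxyphenyl)magnesium bromide | COc1ccc([Mg]Br)cc1OC | intermediate
19 | (R)-(3,4-dimethoxyphenyl)[(3R,4S,5S)-5-(3,4-dimethoxyphenyl)-4-methyltetrahydrofuran-3-yl]methanol | COc1ccc([C@H]2OC[C@H]([C@@H](O)c3ccc(OC)c(OC)c3)[C@@H]2C)cc1OC | target

**Step count and risk**

Total: 11 steps. Longest linear sequence: 9 steps (steps 1, 2, 5–11 from 1; equally steps 3–11 from 6).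

Least certain steps:

Step 5 (key step). The most likely failures are loss of the ylide to self-trapping and insufficient exo/endo discrimination at C2. Self-trapping is a concern because the veratryl chloro ether from step 4 ionises as soon as it is formed and can condense with itself or with adventitious aldehyde. Exo/endo discrimination is a concern because only sterics decide it; facial and regiochemical control are better founded.

The fallback replaces the concerted union by a stepwise formation of the same two bonds. It sets out from 5 and 6 and returns at 11.
- Photosensitised radical addition of methanol to 5 (benzophenone, hν, MeOH) should place a hydroxymethyl group on the β-carbon anti to the alkoxy group. This gives (4R,5S)-4-(hydroxymethyl)-5-menthyloxydihydrofuran-2(3H)-one F1 and forms C5–C4.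
- Aldehyde 6 is converted with HC(OMe)3 and catalytic p-TsOH into veratraldehyde dimethyl acetal F2.
- Exchange of one methoxy group of F2 for the hydroxyl of F1 (PPTS, toluene, removal of methanol) gives the mixed methyl acetal F3.
- TMSOTf and iPr2NEt in CH2Cl2 at −78 °C should form the silyl ketene acetal of the lactone and ionise the acetal. An intramolecular Mukaiyama-type addition to the tethered oxocarbenium ion then forms C2–C3 and delivers 11, the five-membered ring enforcing the cis fusion.

Step 6. The most likely failure is incomplete or reversible ring opening, because the cyclic pseudo-ester and the open ester acetal can equilibrate in acidic methanol. Acid-induced solvolysis of the benzylic C2–O1 bond is a second concern.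

The fallback gives up the oxidation-level differentiation and uses steric differentiation after full reduction, with no acid. It sets out from 11 and returns at 16, so it also bypasses step 10.
- LiAlH4 in THF reduces 11 to the diol [(2S,3R,4S)-2-(3,4-dimethoxyphenyl)tetrahydrofuran-3,4-diyl]dimethanol F4, with release of the auxiliary.
- The less hindered hydroxymethyl group on C4 is silylated with tert-butyl(chloro)diphenylsilane and imidazole at −20 °C to give the mono-silyl ether F5.
- Tosylation of the remaining hydroxyl gives the silyl ether tosylate F6.
- LiEt3BH gives the C3-methyl silyl ether F7.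
- Bu4NF frees the primary alcohol [(3S,4S,5S)-5-(3,4-dimethoxyphenyl)-4-methyltetrahydrofuran-3-yl]methanol F8.
- Dess–Martin oxidation under buffered conditions gives 16.

Step 10. The most likely failure is epimerisation at C4 through the enol of the newly freed aldehyde, which would relieve the cis C3/C4 interaction, or acid-induced opening at C2 during the hydrolysis.

The fallback relays the carbonyl through a sulfur acetal, so that the aldehyde is released by alkylation at neutral pH and not by aqueous acid. It sets out from 15 and returns at 16. Transthioacetalisation of 15 with propane-1,3-dithiol and catalytic iodine in CH2Cl2 gives the dithiane 2-[(3R,4S,5S)-5-(3,4-dimethoxyphenyl)-4-methyltetrahydrofuran-3-yl]-1,3-dithiane F9. Alkylative hydrolysis (MeI, CaCO3, aqueous MeCN) then frees 16 under buffered conditions.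

Step 11. The most likely failure is poor facial selectivity at C6. A magnesium chelate between the carbonyl oxygen and O1 could compete with the Felkin–Anh pathway, and enolisation of 16 would erode C4.

The fallback moves C6 control from substrate-controlled C–C bond formation to reagent-controlled C–H bond formation. It sets out from 16 and returns at 19. The addition is run as in step 11 and the crude mixture of 19 and its C6 epimer, the (S)-carbinol F10, is oxidised with Dess–Martin periodinane to the aryl ketone (3,4-dimethoxyphenyl)[(3R,4S,5S)-5-(3,4-dimethoxyphenyl)-4-methyltetrahydrofuran-3-yl]methanone F11. Corey–Bakshi–Shibata reduction with the 2-methyl-oxazaborolidine of the appropriate hand and BH3·SMe2, which treats the aryl group as the large substituent, should then deliver the 6R alcohol 19.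

**Further compounds**

F1 | step 5 | (4R,5S)-4-(hydroxymethyl)-5-{[(1S,2R,5S)-2-isopropyl-5-methylcyclohexyl]oxy}dihydrofuran-2(3H)-one | OC[C@H]1CC(=O)O[C@@H]1O[C@H]1C[C@@H](C)CC[C@@H]1C(C)C
F2 | step 5 | 4-(dimethoxymethyl)-1,2-dimethoxybenzene | COc1ccc(C(OC)OC)cc1OC
F3 | step 5 | (4R,5S)-4-{[(3,4-dimethoxyphenyl)(methoxy)methoxy]methyl}-5-{[(1S,2R,5S)-2-isopropyl-5-methylcyclohexyl]oxy}dihydrofuran-2(3H)-one (both epimers at the new acetal carbon) | COc1ccc(C(OC)OC[C@H]2CC(=O)O[C@@H]2O[C@H]2C[C@@H](C)CC[C@@H]2C(C)C)cc1OC
F4 | step 6 | [(2S,3R,4S)-2-(3,4-dimethoxyphenyl)tetrahydrofuran-3,4-diyl]dimethanol | COc1ccc([C@H]2OC[C@H](CO)[C@@H]2CO)cc1OC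
F5 | step 6 | {(2S,3R,4R)-4-{[tert-butyl(diphenyl)silyl]oxymethyl}-2-(3,4-dimethoxyphenyl)tetrahydrofuran-3-yl}methanol | COc1ccc([C@H]2OC[C@H](CO[Si](c3ccccc3)(c3ccccc3)C(C)(C)C)[C@@H]2CO)cc1OC
F6 | step 6 | {(2S,3R,4R)-4-{[tert-butyl(diphenyl)silyl]oxymethyl}-2-(3,4-dimethoxyphenyl)tetrahydrofuran-3-yl}methyl 4-methylbenzenesulfonate | COc1ccc([C@H]2OC[C@H](CO[Si](c3ccccc3)(c3ccccc3)C(C)(C)C)[C@@H]2COS(=O)(=O)c2ccc(C)cc2)cc1OC
F7 | step 6 | tert-butyl{[(3R,4S,5S)-5-(3,4-dimethoxyphenyl)-4-methyltetrahydrofuran-3-yl]methoxy}diphenylsilane | COc1ccc([C@H]2OC[C@H](CO[Si](c3ccccc3)(c3ccccc3)C(C)(C)C)[C@@H]2C)cc1OC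
F8 | step 6 | [(3S,4S,5S)-5-(3,4-dimethoxyphenyl)-4-methyltetrahydrofuran-3-yl]methanol | COc1ccc([C@H]2OC[C@H](CO)[C@@H]2C)cc1OC
F9 | step 10 | 2-[(3R,4S,5S)-5-(3,4-dimethoxyphenyl)-4-methyltetrahydrofuran-3-yl]-1,3-dithiane | COc1ccc([C@H]2OC[C@H](C3SCCCS3)[C@@H]2C)cc1OC
F10 | step 11 | (S)-(3,4-dimethoxyphenyl)[(3R,4S,5S)-5-(3,4-dimethoxyphenyl)-4-methyltetrahydrofuran-3-yl]methanol | COc1ccc([C@H]2OC[C@H]([C@H](O)c3ccc(OC)c(OC)c3)[C@@H]2C)cc1OC
F11 | step 11 | (3,4-dimethoxyphenyl)[(3R,4S,5S)-5-(3,4-dimethoxyphenyl)-4-methyltetrahydrofuran-3-yl]methanone | COc1ccc([C@H]2OC[C@H](C(=O)c3ccc(OC)c(OC)c3)[C@@H]2C)cc1OC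
A1 | alternative 1 | (E)-3-(3,4-dimethoxyphenyl)prop-2-en-1-yl 2-diazo-3-(3,4-dimethoxyphenyl)-3-oxopropanoate | COc1ccc(/C=C/COC(=O)C(=[N+]=[N-])C(=O)c2ccc(OC)c(OC)c2)cc1OC
A2 | alternative 1 | 1-(3,4-dimethoxybenzoyl)-6-exo-(3,4-dimethoxyphenyl)-3-oxabicyclo[3.1.0]hexan-2-one | O=C1OC[C@@H]2[C@@H](c3ccc(OC)c(OC)c3)[C@]12C(=O)c1ccc(OC)c(OC)c1
A3 | alternative 2 | 3-{[(1S)-1-(3,4-dimethoxyphenyl)prop-2-en-1-yl]oxy}-N,N-dimethylpropanamide | COc1ccc([C@H](C=C)OCCC(=O)N(C)C)cc1OC
A4 | alternative 2 | 2-exo-(3,4-dimethoxyphenyl)-3-oxabicyclo[3.2.0]heptan-6-one | COc1ccc([C@H]2OC[C@H]3[C@@H]2CC3=O)cc1OC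
A5 | alternative 2 | (S)-(3,4-dimethoxyphenyl)[(3R,4S,5S)-5-(3,4-dimethoxyphenyl)-4-methyltetrahydrofuran-3-yl]methanol | COc1ccc([C@H]2OC[C@H]([C@H](O)c3ccc(OC)c(OC)c3)[C@@H]2C)cc1OC
A6 | alternative 3 | 4-{(1S)-1-{[3-(3,4-dimethoxyphenyl)prop-2-yn-1-yl]oxy}prop-2-en-1-yl}-1,2-dimethoxybenzene | COc1ccc([C@H](C=C)OCC#Cc2ccc(OC)c(OC)c2)cc1OC
A7 | alternative 3 | (2S,3S,4Z)-4-(3,4-dimethoxybenzylidene)-2-(3,4-dimethoxyphenyl)-3-methyltetrahydrofuran | COc1ccc([C@H]2OC/C(=C\c3ccc(OC)c(OC)c3)[C@@H]2C)cc1OC
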